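**Retrosynthetic overview** (germacrane numbering: C1 ketone, C4=C5, C6 lactone carbinol, C8 methacrylate, C10 tertiary acetate, C13 CH2OAc)
1. The last bond is C5–C6. An electrochemical Ni/Cr alkenyl–aldehyde closure makes the ten-membered ring and the butenolide in the same step.
2. The (Z)-formylacrylate electrophile (C6/C7/C11/C12) comes from a 2-silyl-3,4-disubstituted furan by singlet-oxygen photooxygenation.
3. C1–C2 is formed when a homoallylic alkyllithium (from 3-butyn-1-ol) opens a γ-lactone, which frees O8 for the methacrylate.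
4. C7–C8 is formed by adding a 4-lithiofuran (from 3-furanmethanol) to a lactate-derived aldehyde, followed by translactonisation.
5. Stereochemistry: C10 comes from L-lactic acid, C8 is set from C10, and C6 from C8. Rings form in the order dioxolanone (temporary), γ-lactone (temporary), hydroxybutenolide, then carbocycle plus butenolide.

Assumption: the target is read as (4E,6R,8S,10R); a one-pot sequence counts as one step; 19 and 20 are drawn as open hydroxy ketones (they equilibrate with a five-membered lactol), and 25 is a lactol epimer mixture at C6.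

Step 1
Reactants: 1 (S)-lactic acid (L-lactic acid); 2 pivalaldehyde
Product: 3 (2S,5S)-2-tert-butyl-5-methyl-1,3-dioxolan-4-one (cis)
Conditions: p-TsOH·H2O (cat.), H2SO4 (cat.), pentane, reflux, Dean–Stark; recryst. pentane/Et2O, −78 °C
Reagents that add atoms: none
Why: Acid-catalysed acetalisation with water removal; the lactate centre makes the 2,5-cis acetal the major (about 4:1) and crystalline isomer, so the new acetal centre (2S) is set by the bought one.

Step 2
Reactants: 3 (2S,5S)-2-tert-butyl-5-methyl-1,3-dioxolan-4-one; 4 allyl bromide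
Product: 6 (2S,5R)-2-tert-butyl-5-methyl-5-(prop-2-en-1-yl)-1,3-dioxolan-4-one, via lithium enolate 5 (not isolated)
Conditions: LDA (1.05 equiv), THF, −78 °C; 4, −78 → −30 °C
Reagents that add atoms: none
Why: Seebach self-regeneration of stereocentres (enolate alkylation): the planar enolate keeps only the acetal centre and allyl bromide enters anti to tert-butyl, rebuilding the quaternary carbon (future C10) with overall retention, descriptor 5R.

Step 3
Reactants: 6 (2S,5R)-5-allyl dioxolanone
Product: 7 (2S,5R)-2-tert-butyl-5-methyl-5-(2-oxoethyl)-1,3-dioxolan-4-one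
Conditions: O3, CH2Cl2, −78 °C; Me2S, → rt
Reagents that add atoms: ozone [O-][O+]=O
Why: Ozonolysis with reductive work-up cleaves the only C=C bond and leaves the acetal and carbonyl alone; no stereocentre is touched.

Step 4
Reactants: 8 3-furanmethanol
Product: 10 [2-(tert-butyldimethylsilyl)furan-3-yl]methanol, via silyl ether 9 (not isolated)
Conditions: n-BuLi (1.0 equiv), THF, −78 °C; TBSCl (1.0 equiv), → rt; HMPA, n-BuLi (1.2 equiv), −78 → 0 °C; aq NH4Cl
Reagents that add atoms: tert-butyldimethylsilyl chloride CC(C)(C)[Si](C)(C)Cl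
Why: O-silylation, then C2 lithiation next to the CH2O group triggers a 1,4 O→C silyl shift (retro-Brook rearrangement) driven by alkoxide formation; silicon blocks C2 and marks the future lactone carbonyl C12.

Step 5
Reactants: 10 [2-(tert-butyldimethylsilyl)furan-3-yl]methanol; 7 dioxolanone aldehyde
Product: 13 (3R,5S)-5-[5-(tert-butyldimethylsilyl)-4-(hydroxymethyl)furan-3-yl]-3-hydroxy-3-methyloxolan-2-one (furyl trans to OH), via dilithiofuran 11 (not isolated), via hydroxy dioxolanone 12 (not isolated)
Conditions: 10, n-BuLi (2.2 equiv), DME, 0 °C; cannulate at −78 °C into 7·MgBr2·OEt2 (3 equiv), CH2Cl2; −78 °C → rt; aq NH4Cl; chromatography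
Reagents that add atoms: none
Why: Alkoxide-directed lithiation at C4 (C2 is blocked), then chelation-controlled 1,2-addition: Mg ties the CHO to ring oxygen O1 in a six-membered chelate fused to the rigid dioxolanone, the C5 methyl lies axial over one face, and the furyl group adds anti to it (8S, O8/O10 1,3-syn); the alkoxide then translactonises (5-exo-trig) onto the acylal carbonyl and expels pivalaldehyde.

Step 6
Reactants: 14 3-butyn-1-ol
Product: 16 (E)-4-bromo-3-methylbut-3-en-1-ol, via alkenylalane 15 (not isolated)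
Conditions: Me3Al (3 equiv), Cp2ZrCl2 (0.25 equiv), CH2Cl2, 0 °C → rt; NBS, THF, −30 °C; aq Rochelle salt
Reagents that add atoms: trimethylaluminium C[Al](C)C; N-bromosuccinimide O=C1CCC(=O)N1Br
Why: Negishi zirconium-catalysed carboalumination adds Me and Al syn, with Me on the internal carbon, and bromodealumination proceeds with retention, which fixes the E geometry of the future C4=C5 bond.

Step 7
Reactants: 16 (E)-4-bromo-3-methylbut-3-en-1-ol
Product: 17 (E)-1-bromo-4-iodo-2-methylbut-1-ene
Conditions: I2, PPh3, imidazole, CH2Cl2, 0 °C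
Reagents that add atoms: iodine II
Why: Appel-type (Garegg–Samuelsson) iodination of the primary alcohol through its alkoxyphosphonium salt; the alkenyl bromide is inert.

Step 8
Reactants: 17 (E)-1-bromo-4-iodo-2-methylbut-1-ene; 13 lactone diol
Product: 19 (1E,6R,8S)-1-bromo-8-[5-(tert-butyldimethylsilyl)-4-(hydroxymethyl)furan-3-yl]-6,8-dihydroxy-2,6-dimethyloct-1-en-5-one, via alkyllithium 18 (not isolated)
Conditions: 17 (1.3 equiv), t-BuLi (2.6 equiv), Et2O/pentane, −78 °C, 10 min; add to 13 pre-treated with n-BuLi (2.0 equiv), THF, −78 °C; → −40 °C; aq NH4Cl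
Reagents that add atoms: none
Why: Lithium–iodine exchange at the primary iodide is far faster at −78 °C than Br/Li exchange at the alkenyl bromide, and the alkyllithium adds once to the lactone, which has no α-hydrogens and gives a lactolate stable at low temperature (nucleophilic acyl substitution); this forms C1–C2 and frees O8 while leaving C8 and C10 untouched.

Step 9
Reactants: 19 triol ketone
Product: 21 C13-acetate C8-methacrylate of 19 with free C10-OH (8S,10R), via monoacetate 20 (not isolated)
Conditions: AcCl (1.05 equiv), 2,4,6-collidine, CH2Cl2, −78 °C; then methacrylic anhydride (1.5 equiv), Et3N, DMAP (0.2 equiv), −20 °C → rt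
Reagents that add atoms: acetyl chloride CC(=O)Cl; methacrylic anhydride C=C(C)C(=O)OC(=O)C(C)=C
Why: Low-temperature AcCl/collidine acetylates only the primary alcohol, DMAP-catalysed (Steglich-type) acylation then takes the secondary C8-OH from the open hydroxy-ketone form with retention, and the tertiary OH is too slow to compete.

Step 10
Reactants: 21 C10 alcohol
Product: 22 furan triester (C10-OAc, C13-OAc, C8-methacrylate; 8S,10R; E-alkenyl bromide)
Conditions: Ac2O (10 equiv), Et3N, DMAP (0.5 equiv), CH2Cl2, 35 °C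
Reagents that add atoms: acetic anhydride CC(=O)OC(C)=O
Why: Forcing DMAP-catalysed acetylation of the only remaining (tertiary α-ketol) hydroxyl; the C–O bond at C10 is not broken, so the configuration is kept.

Step 11
Reactants: 22 furan triester
Product: 25 γ-hydroxybutenolide (5-hydroxy-2(5H)-furanone; 3-CH2OAc; 4-side chain; C6 lactol epimers), via endoperoxide 23 (not isolated), via TBS ester 24 (not isolated)
Conditions: O2, tetraphenylporphyrin (1 mol %), CH2Cl2, −78 °C, visible light; then THF/H2O, rt
Reagents that add atoms: dioxygen O=O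
Why: Singlet-oxygen [4+2] photooxygenation of the furan is far faster than an ene reaction at the bromoalkene (the methacrylate is inert), and the silyl shift in the endoperoxide makes the silicon-bearing carbon the carboxyl carbon C12 regiospecifically, leaving C6 at the aldehyde level; C8 and C10 are untouched.

Step 12
Reactants: 25 γ-hydroxybutenolide
Product: 28 target (4E,6R,8S,10R)-10,13-diacetoxy-8-methacryloyloxy-1-oxogermacra-4,7(11)-dien-6,12-olide, via TMS ester 26 (not isolated), via seco alkoxide 27 (not isolated)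
Conditions: CrCl2 (20 mol %), NiCl2·dme/neocuproine (3 mol %), TMSCl (2.5 equiv), 2,6-lutidine (1.2 equiv), Bu4NBF4 (0.1 M), DMF, undivided cell, Al(+)/Ni foam(−), constant current (about 2.5 F/mol), 25 added by syringe pump (final 2 mM), rt; aq citric acid
Reagents that add atoms: none
Why: Proposed new method: cathodic Cr(III)→Cr(II) and Ni(II)→Ni(0) turnover lets Ni(0) insert into the C5–Br bond and hand the alkenyl group to Cr(III), which adds to the formyl group exposed when the lactol is opened as its TMS (Z)-formylacrylate 26, and the Cr alkoxide 27 lactonises onto the cis silyl ester, so the C5–C6 bond, the ten-membered ring and the butenolide form together while TMSCl recycles TMSO–Cr; C6 is set by C8 because A1,3 strain holds H8 in the plane of the tetrasubstituted C7=C11 bond, C9 leaves one face, and only attack of C5 on the opposite face of the s-cis, carboxyl-bound aldehyde avoids a syn-pentane C5/C9 contact, giving 6R (O6 cis to O8); the closest known reaction types are the intermolecular electrochemical Nozaki–Hiyama–Kishi coupling of alkenyl halides with aldehydes and stoichiometric CrCl2/NiCl2 NHK macrocyclisations, neither shown on a lactol-masked aldehyde or for a ten-membered carbocycle.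

**Compound list**
1 | (S)-lactic acid | C[C@H](O)C(=O)O | starting material
2 | pivalaldehyde | CC(C)(C)C=O | starting material
3 | (2S,5S)-2-tert-butyl-5-methyl-1,3-dioxolan-4-one | C[C@@H]1O[C@H](C(C)(C)C)OC1=O | intermediate
4 | allyl bromide | C=CCBr | starting material
5 | lithium enolate of 3 (2S) | CC1=C([O-])O[C@@H](C(C)(C)C)O1.[Li+] | intermediate
6 | (2S,5R)-5-allyl-2-tert-butyl-5-methyl-1,3-dioxolan-4-one | C=CC[C@@]1(C)O[C@H](C(C)(C)C)OC1=O | intermediate
7 | (2S,5R)-2-tert-butyl-5-methyl-5-(2-oxoethyl)-1,3-dioxolan-4-one | O=CC[C@@]1(C)O[C@H](C(C)(C)C)OC1=O | intermediate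
8 | 3-furanmethanol | OCc1ccoc1 | starting material
9 | tert-butyl(furan-3-ylmethoxy)dimethylsilane | CC(C)(C)[Si](C)(C)OCc1ccoc1 | intermediate
10 | [2-(tert-butyldimethylsilyl)furan-3-yl]methanol | CC(C)(C)[Si](C)(C)c1occc1CO | intermediate
11 | 4-lithio-2-TBS-3-(lithiooxymethyl)furan | [Li]OCc1c([Li])coc1[Si](C)(C)C(C)(C)C | intermediate
12 | (2S,5R)-dioxolanone carrying the (2S)-2-furyl-2-hydroxyethyl chain (present as its alkoxide, drawn neutral) | O[C@H](c1coc([Si](C)(C)C(C)(C)C)c1CO)C[C@@]2(C)O[C@H](C(C)(C)C)OC2=O | intermediate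
13 | (3R,5S)-5-[5-TBS-4-(hydroxymethyl)furan-3-yl]-3-hydroxy-3-methyloxolan-2-one | C[C@@]1(O)C[C@@H](c2coc([Si](C)(C)C(C)(C)C)c2CO)OC1=O | intermediate
14 | 3-butyn-1-ol | OCCC#C | starting material
15 | (E)-alkenyl(dimethyl)alane, O-AlMe2 alkoxide | C[Al](C)OCC/C(C)=C/[Al](C)C | intermediate
16 | (E)-4-bromo-3-methylbut-3-en-1-ol | OCC/C(C)=C/Br | intermediate
17 | (E)-1-bromo-4-iodo-2-methylbut-1-ene | ICC/C(C)=C/Br | intermediate
18 | (E)-4-bromo-3-methylbut-3-enyllithium | [Li]CC/C(C)=C/Br | intermediate
19 | (1E,6R,8S)-1-bromo-8-[5-TBS-4-(hydroxymethyl)furan-3-yl]-6,8-dihydroxy-2,6-dimethyloct-1-en-5-one | O[C@H](c1coc([Si](C)(C)C(C)(C)C)c1CO)C[C@@](C)(O)C(=O)CC/C(C)=C/Br | intermediate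
20 | C13-monoacetate of 19 | O[C@H](c1coc([Si](C)(C)C(C)(C)C)c1COC(C)=O)C[C@@](C)(O)C(=O)CC/C(C)=C/Br | intermediate
21 | C13-acetate, C8-methacrylate, C10-OH | C=C(C)C(=O)O[C@H](c1coc([Si](C)(C)C(C)(C)C)c1COC(C)=O)C[C@@](C)(O)C(=O)CC/C(C)=C/Br | intermediate
22 | furan triester (C10-OAc, C13-OAc, C8-methacrylate) | C=C(C)C(=O)O[C@H](c1coc([Si](C)(C)C(C)(C)C)c1COC(C)=O)C[C@@](C)(OC(C)=O)C(=O)CC/C(C)=C/Br | intermediate
23 | furan endoperoxide (2,3,7-trioxabicyclo[2.2.1]heptene, bridgehead epimers) | C=C(C)C(=O)O[C@H](C1=C(COC(C)=O)C2([Si](C)(C)C(C)(C)C)OOC1O2)C[C@@](C)(OC(C)=O)C(=O)CC/C(C)=C/Br | intermediate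
24 | TBS (Z)-formylacrylate | C=C(C)C(=O)O[C@H](/C(C=O)=C(\COC(C)=O)C(=O)O[Si](C)(C)C(C)(C)C)C[C@@](C)(OC(C)=O)C(=O)CC/C(C)=C/Br | intermediate
25 | γ-hydroxybutenolide (C6 epimers) | C=C(C)C(=O)O[C@H](C1=C(COC(C)=O)C(=O)OC1O)C[C@@](C)(OC(C)=O)C(=O)CC/C(C)=C/Br | intermediate
26 | TMS (Z)-formylacrylate | C=C(C)C(=O)O[C@H](/C(C=O)=C(\COC(C)=O)C(=O)O[Si](C)(C)C)C[C@@](C)(OC(C)=O)C(=O)CC/C(C)=C/Br | intermediate
27 | ten-membered (6R)-carbinol TMS ester (present as Cr(III) alkoxide, drawn as the alcohol) | C=C(C)C(=O)O[C@H]1C[C@@](C)(OC(C)=O)C(=O)CC/C(C)=C/[C@@H](O)/C1=C(/COC(C)=O)C(=O)O[Si](C)(C)C | intermediate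
28 | CNP0115165.1 | C=C(C)C(=O)O[C@H]1C[C@@](C)(OC(C)=O)C(=O)CC/C(C)=C/[C@H]2OC(=O)C(COC(C)=O)=C12 | target

**Total step count:** 12. **Longest linear sequence:** 9 (steps 1, 2, 3, 5, 8, 9, 10, 11, 12).

**Three steps most likely to fail**

Step 12 (the new step).
- Risks: silylation may give the closed pseudo-ester instead of 26. Ni(0) may ionise the C13 allylic acetate. Cr(II) or the cathode may reduce the α-acetoxy ketone or the oxo-enoate. Oligomers may form, and C6 selectivity may be low.
- Fallback, from 25 back to 28: give up both the electrolysis and the lactol as electrophile. Open 25 with TMSCHN2 (toluene/MeOH, 0 °C) to the discrete aldehyde methyl (Z)-formylacrylate F1. Close the ring by the classical stoichiometric NHK reaction (CrCl2 8 equiv, NiCl2 1 mol %, DMSO/THF, 1 mM, slow addition) to the macrocyclic hydroxy methyl ester F2. F2 lactonises on PPTS treatment to 28.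

Step 5.
- Risks: the DME carried over from the lithiation may erode Mg chelation, so the C8 ratio may be low or reversed. The aldehyde may also enolise or undergo β-elimination.
- Fallback, from 7 and 10 back to 21: accept the other epimer and correct it by inversion. Run the addition without Mg, which gives the 8R hydroxy dioxolanone F3, and this closes to the (3R,5R)-lactone F4 (separated by chromatography). F4 reacts with 18 as in step 8 to give the 8R triol F5, and AcCl/collidine gives the 8R monoacetate F6. Mitsunobu esterification of F6 with methacrylic acid (PPh3, DIAD, toluene, 0 °C) inverts C8 and delivers 21, so both epimers converge.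

Step 8.
- Risks: competing Br/Li exchange, or double addition to the lactone.
- Fallback, from 17 and 13 back to 19: replace the alkyllithium by a sulfone-stabilised carbanion. Treat 17 with PhSO2Na (DMF, rt) to give the sulfone F7. Deprotonate F7 with LDA (2.2 equiv of anion, THF, −78 °C) and acylate it with 13 (pre-deprotonated as before) to give the β-keto sulfone F8. Reductive desulfonylation with Al–Hg (THF/H2O) gives 19.

**Further compounds**
F1 | step 12 | methyl (Z)-formylacrylate (open methyl ester of 25) | C=C(C)C(=O)O[C@H](/C(C=O)=C(\COC(C)=O)C(=O)OC)C[C@@](C)(OC(C)=O)C(=O)CC/C(C)=C/Br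
F2 | step 12 | ten-membered (6R)-hydroxy methyl ester | C=C(C)C(=O)O[C@H]1C[C@@](C)(OC(C)=O)C(=O)CC/C(C)=C/[C@@H](O)/C1=C(/COC(C)=O)C(=O)OC
F3 | step 5 | 8R hydroxy dioxolanone (C8 epimer of 12) | O[C@@H](c1coc([Si](C)(C)C(C)(C)C)c1CO)C[C@@]2(C)O[C@H](C(C)(C)C)OC2=O
F4 | step 5 | (3R,5R)-5-[5-TBS-4-(hydroxymethyl)furan-3-yl]-3-hydroxy-3-methyloxolan-2-one | C[C@@]1(O)C[C@H](c2coc([Si](C)(C)C(C)(C)C)c2CO)OC1=O
F5 | step 5 | (1E,6R,8R)-triol ketone (C8 epimer of 19) | O[C@@H](c1coc([Si](C)(C)C(C)(C)C)c1CO)C[C@@](C)(O)C(=O)CC/C(C)=C/Br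
F6 | step 5 | 8R C13-monoacetate (C8 epimer of 20) | O[C@@H](c1coc([Si](C)(C)C(C)(C)C)c1COC(C)=O)C[C@@](C)(O)C(=O)CC/C(C)=C/Br
F7 | step 8 | [(3E)-4-bromo-3-methylbut-3-en-1-yl]sulfonylbenzene | O=S(=O)(CC/C(C)=C/Br)c1ccccc1
F8 | step 8 | C2-phenylsulfonyl derivative of 19 (C2 epimers) | O[C@H](c1coc([Si](C)(C)C(C)(C)C)c1CO)C[C@@](C)(O)C(=O)C(C/C(C)=C/Br)S(=O)(=O)c1ccccc1
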